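**Retrosynthetic overview**

1. The strategy rests on the ring B catechol: O3' and O4' each have one free ortho carbon (C2' and C5'), and these carry the prenyl group and C4'' of the 2,2-dimethylpyran (O4', C2'', C3'', C4''), so each oxygen can deliver its own five-carbon unit.
2. C2'–CH2 and C5'–C4'' are cut back to the O3'-(1,1-dimethylallyl), O4'-(1,1-dimethylpropargyl) bis-ether 15 (double aromatic Claisen, then [1,5]-H shift and oxa-6π closure of the pyran); a ring A silyl ether is cleaved last.
3. The two ethers are installed one after the other on a (2S)-flavan 9 carrying O3'-benzyl, O4'-mesyl and O7-triisopropylsilyl.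
4. C2–C1' comes from Suzuki coupling of dihydrocoumarin ketene acetal phosphate 3 with ring B boronate 7; the C2 stereocentre comes from iridium-catalysed asymmetric hydrogenation of 2-aryl-4H-chromene 8.
5. Ring order: rings A and C arrive together in 7-hydroxy-3,4-dihydrocoumarin, ring B is attached at C2, and the pyran ring is closed last.

Key step: step 13

Assumption: atom labels follow flavan numbering (ring C: O1, C2, C3, C4; ring A: C4a to C8a; ring B: C1' to C6'; pyran: O4', C2'', C3'', C4'').
Assumption: the sense of induction of the iridium P,N catalyst on chromene 8 is not predicted here; the ligand antipode that delivers the 2S flavan is to be used, both antipodes being available.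

**Route**

Step 1
Reactants: 1 7-hydroxychroman-2-one (7-hydroxy-3,4-dihydrocoumarin)
Product: 2 7-(triisopropylsilyloxy)chroman-2-one
Conditions: TIPSCl, imidazole, DMF, 0 °C to rt
Reagents that add atoms: triisopropylsilyl chloride, CC(C)[Si](Cl)(C(C)C)C(C)C
Why: Imidazole-assisted O-silylation of the phenol masks the ring A hydroxyl as a heat- and base-stable, fluoride-labile ether before the lactone is enolised.

Step 2
Reactants: 2 7-(triisopropylsilyloxy)chroman-2-one
Product: 3 diphenyl 7-(triisopropylsilyloxy)-4H-chromen-2-yl phosphate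
Conditions: (PhO)2P(O)Cl, KN(SiMe3)2, THF–DMPU, −78 °C (base added to the lactone/chlorophosphate mixture)
Reagents that add atoms: diphenyl chlorophosphate, O=P(Cl)(Oc1ccccc1)Oc1ccccc1
Why: Ketene acetal phosphate formation by O-phosphorylation of the lactone potassium enolate, trapped as it forms at −78 °C so that the aryl-ester enolate does not open to a ketene, should give a stable C2 electrophile for cross-coupling.

Step 3
Reactants: 4 2-(benzyloxy)phenol
Product: 5 2-(benzyloxy)-4-bromophenol
Conditions: NBS, MeCN, 0 °C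
Reagents that add atoms: N-bromosuccinimide, O=C1CCC(=O)N1Br
Why: Electrophilic aromatic bromination is directed para to the free hydroxyl, the stronger donor, which places bromine on the carbon that becomes C1' (para to O4', meta to O3').

Step 4
Reactants: 5 2-(benzyloxy)-4-bromophenol
Product: 6 2-(benzyloxy)-4-bromophenyl methanesulfonate
Conditions: MsCl, Et3N, CH2Cl2, 0 °C
Reagents that add atoms: methanesulfonyl chloride, CS(=O)(=O)Cl
Why: O-sulfonylation gives a phenol mask for O4' that, unlike a silyl or acyl group on a catechol, cannot migrate to the neighbouring phenoxide, is inert to triphenylphosphine-ligated palladium, hydrogenation and DBU, and is later removed by an amide base without touching a silyl ether.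

Step 5
Reactants: 6 2-(benzyloxy)-4-bromophenyl methanesulfonate
Product: 7 2-(benzyloxy)-4-(4,4,5,5-tetramethyl-1,3,2-dioxaborolan-2-yl)phenyl methanesulfonate
Conditions: B2pin2, PdCl2(dppf) (3 mol%), KOAc, 1,4-dioxane, 85 °C
Reagents that add atoms: bis(pinacolato)diboron, CC1(C)OB(OC1(C)C)B1OC(C)(C)C(C)(C)O1
Why: Miyaura borylation converts the aryl bromide into the boronate under weakly basic conditions that leave the sulfonate and benzyl ether intact.

Step 6
Reactants: 3 diphenyl 7-(triisopropylsilyloxy)-4H-chromen-2-yl phosphate, 7 2-(benzyloxy)-4-(4,4,5,5-tetramethyl-1,3,2-dioxaborolan-2-yl)phenyl methanesulfonate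
Product: 8 2-(benzyloxy)-4-[7-(triisopropylsilyloxy)-4H-chromen-2-yl]phenyl methanesulfonate
Conditions: Pd(PPh3)4 (5 mol%), 2 M aq. Na2CO3, DME, 75 °C; chromatography on Et3N-treated silica
Reagents that add atoms: none
Why: Suzuki–Miyaura coupling of a lactone-derived ketene acetal phosphate with an arylboronate forms the C2–C1' bond, and the aryl mesylate is not activated by this zerovalent palladium catalyst.

Step 7
Reactants: 8 2-(benzyloxy)-4-[7-(triisopropylsilyloxy)-4H-chromen-2-yl]phenyl methanesulfonate
Product: 9 2-(benzyloxy)-4-[(2S)-7-(triisopropylsilyloxy)chroman-2-yl]phenyl methanesulfonate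
Conditions: [Ir(cod)(tBu-PHOX)][B(3,5-(CF3)2C6H3)4] (1 mol%, ligand antipode giving 2S), H2 (50 bar), CH2Cl2, rt
Reagents that add atoms: none
Why: Iridium P,N-ligand asymmetric hydrogenation of the trisubstituted cyclic enol ether (a 2-aryl-4H-chromene) adds hydrogen to one face of C2=C3 under catalyst control and so sets C2 as S, while the homogeneous catalyst leaves benzyl ether, sulfonate and silyl ether alone.

Step 8
Reactants: 9 2-(benzyloxy)-4-[(2S)-7-(triisopropylsilyloxy)chroman-2-yl]phenyl methanesulfonate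
Product: 10 2-hydroxy-4-[(2S)-7-(triisopropylsilyloxy)chroman-2-yl]phenyl methanesulfonate
Conditions: H2 (1 atm), 10% Pd/C, EtOAc, rt
Reagents that add atoms: none
Why: Hydrogenolysis of the aryl benzyl ether frees O3' only, and the cyclic benzylic C2–O1 bond, on a ring made electron-poor by the para mesylate, should resist cleavage under these mild conditions.

Step 9
Reactants: 10 2-hydroxy-4-[(2S)-7-(triisopropylsilyloxy)chroman-2-yl]phenyl methanesulfonate, 11 3-chloro-3-methylbut-1-yne
Product: 12 2-(2-methylbut-3-yn-2-yloxy)-4-[(2S)-7-(triisopropylsilyloxy)chroman-2-yl]phenyl methanesulfonate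
Conditions: DBU, CuCl2·2H2O (1 mol%), MeCN, 0 °C
Reagents that add atoms: none
Why: Copper-catalysed propargylic etherification of a phenol with a tertiary propargylic chloride gives the hindered aryl ether at O3' alone, because the neighbouring sulfonate cannot shift to the phenoxide.

Step 10
Reactants: 12 2-(2-methylbut-3-yn-2-yloxy)-4-[(2S)-7-(triisopropylsilyloxy)chroman-2-yl]phenyl methanesulfonate
Product: 13 2-(2-methylbut-3-en-2-yloxy)-4-[(2S)-7-(triisopropylsilyloxy)chroman-2-yl]phenyl methanesulfonate
Conditions: H2 (1 atm), Pd/CaCO3 poisoned with Pb(OAc)2 (Lindlar catalyst), quinoline, EtOAc, rt, stopped after one equivalent of H2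
Reagents that add atoms: none
Why: Lindlar semi-hydrogenation reduces the terminal alkyne to the vinyl group and stops there, which turns the propargyl ether into the 1,1-dimethylallyl ether at room temperature.

Step 11
Reactants: 13 2-(2-methylbut-3-en-2-yloxy)-4-[(2S)-7-(triisopropylsilyloxy)chroman-2-yl]phenyl methanesulfonate
Product: 14 2-(2-methylbut-3-en-2-yloxy)-4-[(2S)-7-(triisopropylsilyloxy)chroman-2-yl]phenol
Conditions: LiN(iPr)2 (2.5 equiv), THF, −78 °C; aq. NH4Cl quench at −78 °C
Reagents that add atoms: none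
Why: Amide-base cleavage of an aryl methanesulfonate (deprotonation of the S-methyl group and E1cB loss of sulfene) frees the 4'-phenoxide at −78 °C without acid, fluoride or hydrogen, so the tertiary allyl ether, the ring A silyl ether and C2 should be left alone.

Step 12
Reactants: 14 2-(2-methylbut-3-en-2-yloxy)-4-[(2S)-7-(triisopropylsilyloxy)chroman-2-yl]phenol, 11 3-chloro-3-methylbut-1-yne
Product: 15 (2S)-2-[3-(2-methylbut-3-en-2-yloxy)-4-(2-methylbut-3-yn-2-yloxy)phenyl]-7-(triisopropylsilyloxy)chroman
Conditions: DBU, CuCl2·2H2O (1 mol%), MeCN, −5 to 0 °C; chromatography on Et3N-treated silica, product kept cold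
Reagents that add atoms: none
Why: The same copper-catalysed propargylic etherification, run cold and briefly, should alkylate O4' without ionising the adjacent tertiary allyl ether or giving the 4'-phenoxide time to open the chroman.

Step 13
Reactants: 15 (2S)-2-[3-(2-methylbut-3-en-2-yloxy)-4-(2-methylbut-3-yn-2-yloxy)phenyl]-7-(triisopropylsilyloxy)chroman
Product: 21 6-[(2S)-7-(triisopropylsilyloxy)chroman-2-yl]-2,2-dimethyl-7-(3-methylbut-2-enyl)-2H-chromen-8-ol (7-O-triisopropylsilyl kazinol B), via C2' prenyl dienone 16 (not isolated), via prenylphenol propargyl ether 17 (not isolated), via C5' allenyl dienone 18 (not isolated), via allenyl catechol 19 (not isolated), via ortho-quinone methide 20 (not isolated)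
Conditions: degassed o-xylene (0.02 M), BHT (5 mol%), base-washed sealed tube, Ar, 110 °C then 145 °C
Reagents that add atoms: none
Why: The O3' 1,1-dimethylallyl ether should undergo a chair-like aromatic Claisen [3,3] shift that joins its CH2 terminus to C2' (dienone 16) and tautomerise to prenylphenol 17, and at the higher temperature the O4' 1,1-dimethylpropargyl ether should shift to C5' (allenyl dienone 18, then allenyl catechol 19). A [1,5]-hydrogen shift from O4'–H to the central allene carbon then gives ortho-quinone methide 20, and the six-membered pyran ring (O4', C2'', C3'', C4'', C5', C4') closes by thermal disrotatory oxa-6π electrocyclisation, which forms the O4'–C2'' bond. The closest known reactions are the thermal rearrangement of aryl 1,1-dimethylallyl ethers to ortho-prenylphenols and of aryl 1,1-dimethylpropargyl ethers to 2,2-dimethyl-2H-chromenes, here run on one ring in one operation. No stereocentre is created, and C2, a benzylic ether carbon, is a spectator under neutral conditions. The selectivity needed is C2' for the allyl unit and C5' for the propargyl unit, and the ring secures it, since the other ortho carbon of each oxygen (C4' and C3') bears oxygen and a shift there cannot rearomatise. A neutral, base-free hydrocarbon solvent at high dilution is chosen so that the short-lived 4'-phenol 19 does not open the chroman through a para-quinone methide and the tertiary allyl ether does not ionise.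

Step 14
Reactants: 21 7-O-triisopropylsilyl kazinol B
Product: 22 kazinol B, 6-[(2S)-7-hydroxychroman-2-yl]-2,2-dimethyl-7-(3-methylbut-2-enyl)-2H-chromen-8-ol
Conditions: TBAF, AcOH, THF, 0 °C
Reagents that add atoms: none
Why: Fluoride cleavage of the aryl silyl ether, buffered with acetic acid so that no free phenoxide is exposed to air, should leave the chromene, the prenyl group and C2 untouched.

**Compound list**

1 | 7-hydroxychroman-2-one (7-hydroxy-3,4-dihydrocoumarin) | O=C1CCc2ccc(O)cc2O1 | starting material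
2 | 7-(triisopropylsilyloxy)chroman-2-one | O=C1CCc2ccc(O[Si](C(C)C)(C(C)C)C(C)C)cc2O1 | intermediate
3 | diphenyl 7-(triisopropylsilyloxy)-4H-chromen-2-yl phosphate | O=P(Oc1ccccc1)(Oc1ccccc1)OC1=CCc2ccc(O[Si](C(C)C)(C(C)C)C(C)C)cc2O1 | intermediate
4 | 2-(benzyloxy)phenol | Oc1ccccc1OCc1ccccc1 | starting material
5 | 2-(benzyloxy)-4-bromophenol | Oc1ccc(Br)cc1OCc1ccccc1 | intermediate
6 | 2-(benzyloxy)-4-bromophenyl methanesulfonate | CS(=O)(=O)Oc1ccc(Br)cc1OCc1ccccc1 | intermediate
7 | 2-(benzyloxy)-4-(4,4,5,5-tetramethyl-1,3,2-dioxaborolan-2-yl)phenyl methanesulfonate | CS(=O)(=O)Oc1ccc(B2OC(C)(C)C(C)(C)O2)cc1OCc1ccccc1 | intermediate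
8 | 2-(benzyloxy)-4-[7-(triisopropylsilyloxy)-4H-chromen-2-yl]phenyl methanesulfonate | CS(=O)(=O)Oc1ccc(C2=CCc3ccc(O[Si](C(C)C)(C(C)C)C(C)C)cc3O2)cc1OCc1ccccc1 | intermediate
9 | 2-(benzyloxy)-4-[(2S)-7-(triisopropylsilyloxy)chroman-2-yl]phenyl methanesulfonate | CS(=O)(=O)Oc1ccc([C@@H]2CCc3ccc(O[Si](C(C)C)(C(C)C)C(C)C)cc3O2)cc1OCc1ccccc1 | intermediate
10 | 2-hydroxy-4-[(2S)-7-(triisopropylsilyloxy)chroman-2-yl]phenyl methanesulfonate | CS(=O)(=O)Oc1ccc([C@@H]2CCc3ccc(O[Si](C(C)C)(C(C)C)C(C)C)cc3O2)cc1O | intermediate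
11 | 3-chloro-3-methylbut-1-yne | CC(C)(Cl)C#C | starting material
12 | 2-(2-methylbut-3-yn-2-yloxy)-4-[(2S)-7-(triisopropylsilyloxy)chroman-2-yl]phenyl methanesulfonate | CS(=O)(=O)Oc1ccc([C@@H]2CCc3ccc(O[Si](C(C)C)(C(C)C)C(C)C)cc3O2)cc1OC(C)(C)C#C | intermediate
13 | 2-(2-methylbut-3-en-2-yloxy)-4-[(2S)-7-(triisopropylsilyloxy)chroman-2-yl]phenyl methanesulfonate | CS(=O)(=O)Oc1ccc([C@@H]2CCc3ccc(O[Si](C(C)C)(C(C)C)C(C)C)cc3O2)cc1OC(C)(C)C=C | intermediate
14 | 2-(2-methylbut-3-en-2-yloxy)-4-[(2S)-7-(triisopropylsilyloxy)chroman-2-yl]phenol | Oc1ccc([C@@H]2CCc3ccc(O[Si](C(C)C)(C(C)C)C(C)C)cc3O2)cc1OC(C)(C)C=C | intermediate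
15 | (2S)-2-[3-(2-methylbut-3-en-2-yloxy)-4-(2-methylbut-3-yn-2-yloxy)phenyl]-7-(triisopropylsilyloxy)chroman | C#CC(C)(C)Oc1ccc([C@@H]2CCc3ccc(O[Si](C(C)C)(C(C)C)C(C)C)cc3O2)cc1OC(C)(C)C=C | intermediate
16 | C2' prenyl dienone: cyclohexa-2,4-dienone with C3' as ketone, sp3 C2' carrying H and prenyl (either configuration), O4' propargyl ether intact | C#CC(C)(C)OC1=CC=C([C@@H]2CCc3ccc(O[Si](C(C)C)(C(C)C)C(C)C)cc3O2)C(CC=C(C)C)C1=O | intermediate (not isolated)
17 | prenylphenol propargyl ether: 6-(2-methylbut-3-yn-2-yloxy)-2-(3-methylbut-2-enyl)-3-[(2S)-7-(triisopropylsilyloxy)chroman-2-yl]phenol | C#CC(C)(C)Oc1ccc([C@@H]2CCc3ccc(O[Si](C(C)C)(C(C)C)C(C)C)cc3O2)c(CC=C(C)C)c1O | intermediate (not isolated)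
18 | C5' allenyl dienone: cyclohexa-2,4-dienone with C4' as ketone, sp3 C5' carrying H and 3-methylbuta-1,2-dienyl (either configuration), 3'-OH and 2'-prenyl in place | CC(C)=C=CC1C=C([C@@H]2CCc3ccc(O[Si](C(C)C)(C(C)C)C(C)C)cc3O2)C(CC=C(C)C)=C(O)C1=O | intermediate (not isolated)
19 | allenyl catechol: 6-(3-methylbuta-1,2-dienyl)-3-(3-methylbut-2-enyl)-4-[(2S)-7-(triisopropylsilyloxy)chroman-2-yl]benzene-1,2-diol | CC(C)=C=Cc1cc([C@@H]2CCc3ccc(O[Si](C(C)C)(C(C)C)C(C)C)cc3O2)c(CC=C(C)C)c(O)c1O | intermediate (not isolated)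
20 | ortho-quinone methide: C4' ketone, exocyclic C5'=CH–CH=C(CH3)2 with the vinyl group cis to the carbonyl | CC(C)=C/C=C1/C=C([C@@H]2CCc3ccc(O[Si](C(C)C)(C(C)C)C(C)C)cc3O2)C(CC=C(C)C)=C(O)C1=O | intermediate (not isolated)
21 | 6-[(2S)-7-(triisopropylsilyloxy)chroman-2-yl]-2,2-dimethyl-7-(3-methylbut-2-enyl)-2H-chromen-8-ol (7-O-triisopropylsilyl kazinol B) | CC(C)=CCc1c([C@@H]2CCc3ccc(O[Si](C(C)C)(C(C)C)C(C)C)cc3O2)cc2c(c1O)OC(C)(C)C=C2 | intermediate
22 | kazinol B, 6-[(2S)-7-hydroxychroman-2-yl]-2,2-dimethyl-7-(3-methylbut-2-enyl)-2H-chromen-8-ol | CC(C)=CCc1c([C@@H]2CCc3ccc(O)cc3O2)cc2c(c1O)OC(C)(C)C=C2 | target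

**Step count**

Total: 14 steps. Longest linear sequence: 12 steps (steps 3 to 14, from 2-(benzyloxy)phenol 4 to kazinol B 22).

**Steps most likely to fail**

Step 13 (key cascade). The tertiary allyl ether may fragment (ionisation or retro-ene loss of the five-carbon unit as isoprene) faster than it shifts to the flanked C2', so that the later heating for the propargyl shift acts on a ring that has lost one arm. Fallback: the prenyl group is built from a primary allyl ether, which cannot fragment in this way, and a cross-metathesis. The fallback sets out from 10. O-allylation (allyl bromide, K2CO3, acetone) should give 2-(allyloxy)-4-[(2S)-7-(triisopropylsilyloxy)chroman-2-yl]phenyl methanesulfonate F1. LiN(iPr)2 in THF at −78 °C should then free 2-(allyloxy)-4-[(2S)-7-(triisopropylsilyloxy)chroman-2-yl]phenol F2. Copper-catalysed etherification with 11 (DBU, CuCl2·2H2O, MeCN, 0 °C) should give (2S)-2-[3-(allyloxy)-4-(2-methylbut-3-yn-2-yloxy)phenyl]-7-(triisopropylsilyloxy)chroman F3. Heating F3 in 1,2-dichlorobenzene at about 180 °C should effect the same double Claisen and pyran closure to 7-allyl-6-[(2S)-7-(triisopropylsilyloxy)chroman-2-yl]-2,2-dimethyl-2H-chromen-8-ol F4. Olefin cross-metathesis of the allyl group with 2-methylbut-2-ene (second-generation Grubbs catalyst RuCl2(=CHPh)(PCy3)(H2IMes), CH2Cl2, 40 °C) should then convert allyl into prenyl, and the route is rejoined at 21.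

Step 7 (asymmetric hydrogenation). Facial selectivity on this particular 2-aryl-4H-chromene may be poor, or turnover may be slowed by the sulfonate or by traces of acid that hydrolyse the enol ether. Fallback: the stereocentre is set at a ketone and transferred with inversion. The fallback sets out from 8. Hydrolysis of the enol ether (1 M HCl, THF, rt) should give 2-(benzyloxy)-4-{3-[2-hydroxy-4-(triisopropylsilyloxy)phenyl]propanoyl}phenyl methanesulfonate F5. Noyori asymmetric transfer hydrogenation (RuCl(p-cymene)[(R,R)-TsDPEN], HCO2H–Et3N, rt) should give 2-(benzyloxy)-4-{(1R)-1-hydroxy-3-[2-hydroxy-4-(triisopropylsilyloxy)phenyl]propyl}phenyl methanesulfonate F6. Intramolecular Mitsunobu etherification (PPh3, DIAD, THF, 0 °C) should close ring C with inversion, and the route is rejoined at 9. The para mesylate makes the benzylic carbon less prone to ionise, which favours clean inversion.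

Step 12 (second etherification). O-alkylation of the 4'-phenol, flanked by the bulky tertiary allyl ether, may be slow; in the meantime the allyl ether may ionise or begin to rearrange, and the 4'-phenoxide may open the chroman at C2 and erode the enantiomeric purity. Fallback: the allyl shift is carried out before the mesylate is removed, so that the alkylation is done on a less hindered phenol with no labile ether present. The fallback sets out from 13. Heating in toluene at about 115 °C (sealed tube) should give 2-hydroxy-3-(3-methylbut-2-enyl)-4-[(2S)-7-(triisopropylsilyloxy)chroman-2-yl]phenyl methanesulfonate F7 by a single aromatic Claisen rearrangement. LiN(iPr)2 (3.5 equiv, THF, −78 °C) should free 3-(3-methylbut-2-enyl)-4-[(2S)-7-(triisopropylsilyloxy)chroman-2-yl]benzene-1,2-diol F8. Copper-catalysed etherification with one equivalent of 11 is expected to go to O4', since O3' is flanked by the prenyl group and O4'. This regioselectivity is the weak point of the fallback, and any O3' ether would have to be separated. The product is 17, here isolated, and heating 17 as in step 13 rejoins the route at 21.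

**Further compounds**

F1 | step 13 | 2-(allyloxy)-4-[(2S)-7-(triisopropylsilyloxy)chroman-2-yl]phenyl methanesulfonate | CS(=O)(=O)Oc1ccc([C@@H]2CCc3ccc(O[Si](C(C)C)(C(C)C)C(C)C)cc3O2)cc1OCC=C
F2 | step 13 | 2-(allyloxy)-4-[(2S)-7-(triisopropylsilyloxy)chroman-2-yl]phenol | Oc1ccc([C@@H]2CCc3ccc(O[Si](C(C)C)(C(C)C)C(C)C)cc3O2)cc1OCC=C
F3 | step 13 | (2S)-2-[3-(allyloxy)-4-(2-methylbut-3-yn-2-yloxy)phenyl]-7-(triisopropylsilyloxy)chroman | C#CC(C)(C)Oc1ccc([C@@H]2CCc3ccc(O[Si](C(C)C)(C(C)C)C(C)C)cc3O2)cc1OCC=C
F4 | step 13 | 7-allyl-6-[(2S)-7-(triisopropylsilyloxy)chroman-2-yl]-2,2-dimethyl-2H-chromen-8-ol | C=CCc1c([C@@H]2CCc3ccc(O[Si](C(C)C)(C(C)C)C(C)C)cc3O2)cc2c(c1O)OC(C)(C)C=C2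
F5 | step 7 | 2-(benzyloxy)-4-{3-[2-hydroxy-4-(triisopropylsilyloxy)phenyl]propanoyl}phenyl methanesulfonate | CS(=O)(=O)Oc1ccc(C(=O)CCc2ccc(O[Si](C(C)C)(C(C)C)C(C)C)cc2O)cc1OCc1ccccc1
F6 | step 7 | 2-(benzyloxy)-4-{(1R)-1-hydroxy-3-[2-hydroxy-4-(triisopropylsilyloxy)phenyl]propyl}phenyl methanesulfonate | CS(=O)(=O)Oc1ccc([C@H](O)CCc2ccc(O[Si](C(C)C)(C(C)C)C(C)C)cc2O)cc1OCc1ccccc1
F7 | step 12 | 2-hydroxy-3-(3-methylbut-2-enyl)-4-[(2S)-7-(triisopropylsilyloxy)chroman-2-yl]phenyl methanesulfonate | CS(=O)(=O)Oc1ccc([C@@H]2CCc3ccc(O[Si](C(C)C)(C(C)C)C(C)C)cc3O2)c(CC=C(C)C)c1O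
F8 | step 12 | 3-(3-methylbut-2-enyl)-4-[(2S)-7-(triisopropylsilyloxy)chroman-2-yl]benzene-1,2-diol | Oc1ccc([C@@H]2CCc3ccc(O[Si](C(C)C)(C(C)C)C(C)C)cc3O2)c(CC=C(C)C)c1O
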